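Assumption: the target SMILES contains no stereocentre and no stereogenic double bond, so Kanzonol E is achiral and "single enantiomer" means the one achiral compound; no stereocontrol is needed.

**Retrosynthetic overview**

- Kanzonol E ⇒ (C2=C3 desaturation, O1–C2 oxa-Michael, Cα–Cβ aldol) 2,4-dihydroxy-5-prenylacetophenone + 2,2-dimethyl-2H-chromene-6-carbaldehyde. In the forward direction this is chalcone → flavanone → flavone, run in one flask from the two unprotected halves.
- Chromene aldehyde ⇒ (oxa-6π closure of an o-quinone methide, dehydrogenation) 4-hydroxy-3-prenylbenzaldehyde, i.e. oxidative cyclisation of an o-prenylphenol.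
- Both prenylphenols ⇒ direct C-prenylation of 4-hydroxybenzaldehyde and of 2,4-dihydroxyacetophenone.
- Ring order: the pyran ring of the chromene first, the γ-pyrone ring last. The A-ring prenylphenol is brought in only after the DDQ step, so it never meets DDQ and stays open.

**Route**

Step 1
Reactants: 1 4-hydroxybenzaldehyde; 2 prenyl bromide (1-bromo-3-methylbut-2-ene)
Product: 3 4-hydroxy-3-(3-methylbut-2-en-1-yl)benzaldehyde
Conditions: 2 (1.1 equiv), 10% aq KOH (1.1 equiv), rt, 24 h; then 1 M HCl, chromatography
Reagents that add atoms: prenyl bromide (2), CC(C)=CCBr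
Why: Ortho C-alkylation of an ambident phenoxide in water (hydrogen bonding masks the oxygen; the para position is blocked by CHO), the chemical counterpart of an aromatic prenyltransferase; the O-prenyl ether and unreacted 1 are separated, and no stereocentre is formed.

Step 2
Reactants: 3 4-hydroxy-3-(3-methylbut-2-en-1-yl)benzaldehyde
Product: 5 2,2-dimethyl-2H-chromene-6-carbaldehyde, via o-quinone methide 4 (not isolated)
Conditions: DDQ (1.2 equiv), PhH, reflux, 3 h
Reagents that add atoms: none
Why: DDQ oxidative cyclisation of an o-prenylphenol: hydride abstraction from the benzylic/allylic CH2 gives the (Z)-o-quinone methide 4, which closes by oxa-6π electrocyclisation to the 2,2-dimethyl-2H-chromene; the aldehyde is inert to DDQ and no stereocentre is formed.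

Step 3
Reactants: 6 2,4-dihydroxyacetophenone; 7 2-methylbut-3-en-2-ol
Product: 8 1-[2,4-dihydroxy-5-(3-methylbut-2-en-1-yl)phenyl]ethan-1-one
Conditions: 7 (1.2 equiv), BF3·OEt2 (0.3 equiv), 1,4-dioxane, rt, 4 h; chromatography
Reagents that add atoms: 2-methylbut-3-en-2-ol (7), C=CC(C)(C)O
Why: Lewis-acid Friedel–Crafts C-prenylation: the dimethylallyl cation from the tertiary allylic alcohol attacks through its primary terminus at C5 (para to the 2-OH, ortho to the 4-OH, not flanked by both oxygens), giving the 5-prenyl isomer as main product; the minor 3-isomer and bis-prenyl material are removed, and no stereocentre is formed.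

Step 4
Reactants: 8 1-[2,4-dihydroxy-5-(3-methylbut-2-en-1-yl)phenyl]ethan-1-one; 5 2,2-dimethyl-2H-chromene-6-carbaldehyde
Product: 11 Kanzonol E, via chalcone 9 (not isolated), via flavanone 10 (not isolated)
Conditions: 5 (1.1 equiv), pyrrolidine (1.0 equiv), DMSO, 80 °C, 8 h; then I2 (20 mol%), 130 °C, 4 h; aq Na2S2O3 work-up
Reagents that add atoms: none
Why: Domino Claisen–Schmidt condensation (pyrrolidine enamine/iminium catalysis) to (E)-chalcone 9, oxa-Michael addition of the 2'-OH to racemic flavanone 10 (its C2 centre is formed without control and erased at once), then iodine-catalysed α-iodination/HI elimination with DMSO as terminal oxidant; the amine keeps the medium non-acidic so the free o-prenylphenol and the chromene are not cyclised, and the product has no stereocentre.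

**Compound list**

1 | 4-hydroxybenzaldehyde | O=Cc1ccc(O)cc1 | starting material
2 | prenyl bromide (1-bromo-3-methylbut-2-ene) | CC(C)=CCBr | starting material
3 | 4-hydroxy-3-(3-methylbut-2-en-1-yl)benzaldehyde | CC(C)=CCc1cc(C=O)ccc1O | intermediate
4 | o-quinone methide, 3-[(Z)-3-methylbut-2-en-1-ylidene]-4-oxocyclohexa-1,5-diene-1-carbaldehyde (not isolated) | O=CC1=C/C(=C/C=C(C)C)C(=O)C=C1 | intermediate
5 | 2,2-dimethyl-2H-chromene-6-carbaldehyde | CC1(C)C=Cc2cc(C=O)ccc2O1 | intermediate
6 | 2,4-dihydroxyacetophenone | CC(=O)c1ccc(O)cc1O | starting material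
7 | 2-methylbut-3-en-2-ol | C=CC(C)(C)O | starting material
8 | 1-[2,4-dihydroxy-5-(3-methylbut-2-en-1-yl)phenyl]ethan-1-one | CC(=O)c1cc(CC=C(C)C)c(O)cc1O | intermediate
9 | chalcone, (E)-1-[2,4-dihydroxy-5-(3-methylbut-2-en-1-yl)phenyl]-3-(2,2-dimethyl-2H-chromen-6-yl)prop-2-en-1-one (not isolated) | CC(C)=CCc1cc(C(=O)/C=C/c2ccc3c(c2)C=CC(C)(C)O3)c(O)cc1O | intermediate
10 | flavanone, racemic 2-(2,2-dimethyl-2H-chromen-6-yl)-7-hydroxy-6-(3-methylbut-2-en-1-yl)chroman-4-one (not isolated) | CC(C)=CCc1cc2c(cc1O)OC(c1ccc3c(c1)C=CC(C)(C)O3)CC2=O | intermediate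
11 | Kanzonol E, 2-(2,2-dimethyl-2H-chromen-6-yl)-7-hydroxy-6-(3-methylbut-2-en-1-yl)-4H-chromen-4-one (achiral) | CC(C)=CCc1cc2c(=O)cc(-c3ccc4c(c3)C=CC(C)(C)O4)oc2cc1O | target

**Totals**

Total step count: 4.
Longest linear sequence: 3 steps (steps 1, 2 and 4; step 3 is the one-step second branch).

**Steps most likely to fail, with fallbacks**

Step 4 (highest risk). Three things can go wrong:
- The aldol may be slow, because the 4-OH of 8 is largely a phenoxide under amine base.
- Iodine may attack the free 7-OH/6-prenyl pair (iodoetherification, or HI-promoted chroman formation).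
- Iodine may iodinate C8.

The fallback sets out from 5 and 8 and comes back at 11. The condensation is run without iodine (pyrrolidine, EtOH, 70 °C; or, if the amine-mediated aldol stalls, 50% aq KOH/EtOH to the isolated chalcone 9, then NaOAc, EtOH, reflux) and flavanone 10 is isolated. Its phenol is capped with Ac2O/pyridine at rt to give the racemic 7-acetoxyflavanone F1. Because an acetylated phenol cannot form a quinone methide, the A-ring prenyl group should not be cyclised by DDQ, and F1 is dehydrogenated with DDQ in refluxing 1,4-dioxane (hydride abstraction at C2, assisted by O1 and the para chromene oxygen) to the 7-acetoxyflavone F2. Catalytic K2CO3 in MeOH at rt then removes the acetate to give 11.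

Step 3 (regioselectivity). The C5/C3 ratio is modest and bis-prenylation and acid-induced chroman formation compete, so a yield of about 25–35% is expected. The fallback sets out from 6 and comes back at 8. Bromination with NBS (1.0 equiv, MeCN, 0 °C) should go mainly at C5, giving 1-(5-bromo-2,4-dihydroxyphenyl)ethan-1-one F3. A ligand-controlled, α-selective Suzuki–Miyaura coupling with 3-methylbut-2-en-1-ylboronic acid pinacol ester (Pd/bulky di-tert-butylbiarylphosphine, aq K3PO4, MeCN, 70 °C) then places the linear prenyl group at the halogen position and gives 8.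

Step 1 (C- versus O-alkylation). O-prenylation competes and the yield is expected to be about 30–40%. The fallback sets out from 1 and comes back at 5, replacing steps 1 and 2. O-Alkylation of 1 with 3-chloro-3-methylbut-1-yne (K2CO3, KI, cat. CuI, acetone, reflux) gives 4-[(2-methylbut-3-yn-2-yl)oxy]benzaldehyde F4. Heating F4 in N,N-diethylaniline at 190 °C triggers the aryl propargyl ether Claisen rearrangement and [1,5]-H shift, which arrive at the same quinone methide 4; this closes by the same oxa-6π electrocyclisation to 5.

**Further compounds**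

F1 | step 4 | racemic 2-(2,2-dimethyl-2H-chromen-6-yl)-6-(3-methylbut-2-en-1-yl)-4-oxochroman-7-yl acetate | CC(=O)Oc1cc2c(cc1CC=C(C)C)C(=O)CC(c1ccc3c(c1)C=CC(C)(C)O3)O2
F2 | step 4 | 2-(2,2-dimethyl-2H-chromen-6-yl)-6-(3-methylbut-2-en-1-yl)-4-oxo-4H-chromen-7-yl acetate | CC(=O)Oc1cc2oc(-c3ccc4c(c3)C=CC(C)(C)O4)cc(=O)c2cc1CC=C(C)C
F3 | step 3 | 1-(5-bromo-2,4-dihydroxyphenyl)ethan-1-one | CC(=O)c1cc(Br)c(O)cc1O
F4 | step 1 | 4-[(2-methylbut-3-yn-2-yl)oxy]benzaldehyde | C#CC(C)(C)Oc1ccc(C=O)cc1
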